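**Strategy.** The route rests on a two-bond cut of the 2,3,4,7-tetrahydrooxepine ring (O1, quaternary C2, C3–C7): O1–C7 (allylic CH2) and C2–C3. The ring unit C3–C4–C5=C6–C7 is the opened form of a 1,1-disubstituted vinylcyclopropane, and O1–C2 is a ketone carbonyl. A rhodium-catalysed hetero-[5+2] cycloaddition should therefore join a vinylcyclopropane that already carries the whole coumarate side chain with a 2-oxo ester in which the aryl ketone is masked as a methyl enol ether, so that C2 is a true, non-enolised ketone. One operation builds the seven-membered ring, the C5=C6 alkene and the quaternary C2 stereocentre; fluoride, then acid, releases the target.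

Key step: step 9

Assumption: the sense of induction of step 9 cannot be predicted with confidence; the route is written for the BINAP enantiomer that delivers the 2R series in a pilot run.
Assumption: the enol ether double bond of 15–18 is drawn E; its geometry is of no consequence because this carbon becomes the ketone in step 10.
Abbreviation: TBS = tert-butyldimethylsilyl.

**Step 1**
Reactants: 1 cyclopropyl methyl ketone; 2 prenyl bromide (1-bromo-3-methylbut-2-ene)
Product: 4 1-cyclopropyl-5-methylhex-4-en-1-one, via lithium enolate 3 (not isolated)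
Conditions: LDA, THF, −78 °C; then 2, −78 °C to 0 °C
Reagents that add atoms: none
Why: Kinetic deprotonation occurs at the CH3 group (the cyclopropyl C–H is not removed) and the lithium enolate is alkylated by the primary allylic bromide in an SN2 enolate alkylation; no stereocentre is formed.

**Step 2**
Reactants: 4 1-cyclopropyl-5-methylhex-4-en-1-one
Product: 5 (4E)-1-cyclopropyl-6-hydroxy-5-methylhex-4-en-1-one
Conditions: SeO2 (0.3 equiv), t-BuOOH (2.5 equiv), salicylic acid (10 mol %), CH2Cl2, 0 °C to rt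
Reagents that add atoms: selenium dioxide O=[Se]=O (delivers the oxygen, catalytic); tert-butyl hydroperoxide CC(C)(C)OO (stoichiometric oxygen source)
Why: Catalytic SeO2 allylic oxidation (Riley-type; ene reaction, then [2,3]-sigmatropic shift) hydroxylates the (E)-methyl group of the trisubstituted alkene, which fixes the E geometry of the side-chain alkene; α-oxidation of the ketone is slow at room temperature.

**Step 3**
Reactants: 5 (4E)-1-cyclopropyl-6-hydroxy-5-methylhex-4-en-1-one
Product: 6 (2E)-6-cyclopropyl-2-methylhepta-2,6-dien-1-ol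
Conditions: Ph3PCH3Br (2.5 equiv), KOtBu (2.4 equiv), THF, 0 °C to rt
Reagents that add atoms: methyltriphenylphosphonium bromide C[P+](c1ccccc1)(c1ccccc1)c1ccccc1.[Br-]
Why: Wittig methylenation of the cyclopropyl ketone (the hydroxyl is carried as its alkoxide, hence the excess ylide) gives the 1,1-disubstituted vinylcyclopropane without touching the trisubstituted alkene.

**Step 4**
Reactants: 7 p-coumaric acid
Product: 9 (2E)-3-{4-[(tert-butyldimethylsilyl)oxy]phenyl}prop-2-enoic acid, via bis-silylated coumarate 8 (not isolated)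
Conditions: TBSCl (2.3 equiv), imidazole, DMF, rt; then AcOH/THF/H2O, rt
Reagents that add atoms: tert-butyldimethylsilyl chloride CC(C)(C)[Si](C)(C)Cl
Why: Imidazole-promoted silylation of phenol and acid is followed by selective mild hydrolysis of the labile silyl ester, which leaves the aryl silyl ether (standard protecting-group chemistry).

**Step 5**
Reactants: 6 (2E)-6-cyclopropyl-2-methylhepta-2,6-dien-1-ol; 9 (2E)-3-{4-[(tert-butyldimethylsilyl)oxy]phenyl}prop-2-enoic acid
Product: 10 (2E)-6-cyclopropyl-2-methylhepta-2,6-dien-1-yl (2E)-3-{4-[(tert-butyldimethylsilyl)oxy]phenyl}prop-2-enoate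
Conditions: EDC·HCl, DMAP (cat.), CH2Cl2, 0 °C to rt
Reagents that add atoms: none
Why: Steglich-type carbodiimide esterification of the primary allylic alcohol runs under neutral conditions that should leave the vinylcyclopropane and both alkene geometries intact.

**Step 6**
Reactants: 11 methyl 2,5-dihydroxybenzoate
Product: 12 methyl 2,5-bis[(tert-butyldimethylsilyl)oxy]benzoate
Conditions: TBSCl (2.5 equiv), imidazole, DMAP (cat.), DMF, 50 °C
Reagents that add atoms: tert-butyldimethylsilyl chloride CC(C)(C)[Si](C)(C)Cl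
Why: Imidazole-promoted silylation protects both phenols; the hydrogen-bonded ortho-phenol is the reason for the mild heating.

**Step 7**
Reactants: 12 methyl 2,5-bis[(tert-butyldimethylsilyl)oxy]benzoate
Product: 13 1,4-bis[(tert-butyldimethylsilyl)oxy]-2-(1-methoxyethenyl)benzene
Conditions: Cp2TiMe2 (2.5 equiv), toluene, 65 °C, dark; filtration through basic alumina
Reagents that add atoms: dimethyltitanocene C[Ti](C)(C1C=CC=C1)C1C=CC=C1
Why: Petasis methylenation of the ester carbonyl (titanocene methylidene, [2+2]/retro-[2+2]) gives the α-methoxystyrene under conditions that are neither acidic nor basic towards the silyl ethers.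

**Step 8**
Reactants: 13 1,4-bis[(tert-butyldimethylsilyl)oxy]-2-(1-methoxyethenyl)benzene; 14 oxalyl chloride
Product: 16 2-(trimethylsilyl)ethyl (3E)-4-{2,5-bis[(tert-butyldimethylsilyl)oxy]phenyl}-4-methoxy-2-oxobut-3-enoate, via acid chloride 15 (not isolated)
Conditions: 14 (1.3 equiv), 2,6-lutidine, CH2Cl2, −20 °C to rt; concentrate; then Me3SiCH2CH2OH, 2,6-lutidine, CH2Cl2, 0 °C
Reagents that add atoms: 2-(trimethylsilyl)ethanol C[Si](C)(C)CCO
Why: Electrophilic β-acylation of the electron-rich enol ether by oxalyl chloride (addition, then loss of HCl; the known entry to 4-alkoxy-2-oxobut-3-enoates) is followed by esterification of the remaining acid chloride.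

**Step 9**
Reactants: 10 (2E)-6-cyclopropyl-2-methylhepta-2,6-dien-1-yl (2E)-3-{4-[(tert-butyldimethylsilyl)oxy]phenyl}prop-2-enoate; 16 2-(trimethylsilyl)ethyl (3E)-4-{2,5-bis[(tert-butyldimethylsilyl)oxy]phenyl}-4-methoxy-2-oxobut-3-enoate
Product: 17 2-(trimethylsilyl)ethyl (2R)-2-[(1E)-2-{2,5-bis[(tert-butyldimethylsilyl)oxy]phenyl}-2-methoxyethenyl]-6-[(3E)-5-{[(2E)-3-{4-[(tert-butyldimethylsilyl)oxy]phenyl}prop-2-enoyl]oxy}-4-methylpent-3-en-1-yl]-2,3,4,7-tetrahydrooxepine-2-carboxylate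
Conditions: [Rh(cod)2]SbF6 (10 mol %), BINAP (11 mol %, enantiomer chosen for the 2R configuration of 17), H2 then Ar (catalyst activation), ClCH2CH2Cl, 60 °C, slow addition of 10 (1.5 equiv)
Reagents that add atoms: none
Why: Proposed new method: cationic monovalent rhodium should open the vinyl-activated cyclopropane bond of 10 to a rhodacyclohexene (σ-alkyl at the ring CH2, π-allyl over the former vinyl group), the chelated, ester-activated ketone of 16 should insert into the Rh–CH2 bond, and the trivalent rhodium alkoxide so formed should close the ring by C–O reductive elimination at the CH2 terminus of the allyl; the closest known reaction types are the rhodium-catalysed [5+2] and [5+1] cycloadditions of vinylcyclopropanes with alkynes and with CO and the cationic rhodium/bisphosphine [2+2+2] cycloaddition of diynes with activated ketones as C=O partners. The oxepene is closed in a formal hetero-[5+2] mode, its last bond (O1–C7) by reductive elimination from an eight-membered oxarhodacycle. The C2 stereocentre is set in the carbonyl insertion under catalyst control, the C2-symmetric bisphosphine on rhodium selecting one face of the two-point-bound 1,2-dicarbonyl unit. The step needs the orientation C2-to-alkyl and O1-to-allyl, which the polarity match (nucleophilic σ-alkyl and electrophilic cationic π-allyl against the polarised C=O) should secure, an allyl-first adduct being a tertiary homoallyl alkoxide that can revert by β-allyl elimination. It also needs seven- over five-membered C–O closure, favoured at the primary, unhindered allyl terminus, and chemoselectivity for the ketone, secured because the enol-ether carbon of 16 is fully substituted and the other alkenes are trisubstituted or electron-poor.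

**Step 10**
Reactants: 17 2-(trimethylsilyl)ethyl (2R)-2-[(1E)-2-{2,5-bis[(tert-butyldimethylsilyl)oxy]phenyl}-2-methoxyethenyl]-6-[(3E)-5-{[(2E)-3-{4-[(tert-butyldimethylsilyl)oxy]phenyl}prop-2-enoyl]oxy}-4-methylpent-3-en-1-yl]-2,3,4,7-tetrahydrooxepine-2-carboxylate
Product: 19 (2R)-2-[2-(2,5-dihydroxyphenyl)-2-oxoethyl]-6-[(3E)-5-{[(2E)-3-(4-hydroxyphenyl)prop-2-enoyl]oxy}-4-methylpent-3-en-1-yl]-2,3,4,7-tetrahydrooxepine-2-carboxylic acid (CNP0602535.1), via desilylated enol ether acid 18 (not isolated)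
Conditions: TBAF (6 equiv), THF, 0 °C to rt, under Ar; then 1 M aq. HCl to pH 1–2, THF/H2O, 0 °C to rt
Reagents that add atoms: water O
Why: Fluoride cleaves the three aryl silyl ethers and fragments the 2-(trimethylsilyl)ethyl ester (to ethene and Me3SiF) while the ketone is still masked, so no base-labile β-alkoxy ketone is present, and aqueous acid then hydrolyses the aryl enol ether to the ketone; C2 is not touched.

**Compound list**
1 | cyclopropyl methyl ketone (1-cyclopropylethan-1-one) | CC(=O)C1CC1 | starting material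
2 | prenyl bromide (1-bromo-3-methylbut-2-ene) | CC(C)=CCBr | starting material
3 | lithium 1-cyclopropylethen-1-olate | [Li]OC(=C)C1CC1 | intermediate (not isolated)
4 | 1-cyclopropyl-5-methylhex-4-en-1-one | CC(C)=CCCC(=O)C1CC1 | intermediate
5 | (4E)-1-cyclopropyl-6-hydroxy-5-methylhex-4-en-1-one | C/C(=C\CCC(=O)C1CC1)CO | intermediate
6 | (2E)-6-cyclopropyl-2-methylhepta-2,6-dien-1-ol | C/C(=C\CCC(=C)C1CC1)CO | intermediate
7 | p-coumaric acid ((2E)-3-(4-hydroxyphenyl)prop-2-enoic acid) | OC(=O)/C=C/c1ccc(O)cc1 | starting material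
8 | tert-butyldimethylsilyl (2E)-3-{4-[(tert-butyldimethylsilyl)oxy]phenyl}prop-2-enoate | CC(C)(C)[Si](C)(C)OC(=O)/C=C/c1ccc(O[Si](C)(C)C(C)(C)C)cc1 | intermediate (not isolated)
9 | (2E)-3-{4-[(tert-butyldimethylsilyl)oxy]phenyl}prop-2-enoic acid | OC(=O)/C=C/c1ccc(O[Si](C)(C)C(C)(C)C)cc1 | intermediate
10 | (2E)-6-cyclopropyl-2-methylhepta-2,6-dien-1-yl (2E)-3-{4-[(tert-butyldimethylsilyl)oxy]phenyl}prop-2-enoate | C/C(=C\CCC(=C)C1CC1)COC(=O)/C=C/c1ccc(O[Si](C)(C)C(C)(C)C)cc1 | intermediate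
11 | methyl 2,5-dihydroxybenzoate | COC(=O)c1cc(O)ccc1O | starting material
12 | methyl 2,5-bis[(tert-butyldimethylsilyl)oxy]benzoate | COC(=O)c1cc(O[Si](C)(C)C(C)(C)C)ccc1O[Si](C)(C)C(C)(C)C | intermediate
13 | 1,4-bis[(tert-butyldimethylsilyl)oxy]-2-(1-methoxyethenyl)benzene | COC(=C)c1cc(O[Si](C)(C)C(C)(C)C)ccc1O[Si](C)(C)C(C)(C)C | intermediate
14 | oxalyl chloride | ClC(=O)C(=O)Cl | starting material
15 | (3E)-4-{2,5-bis[(tert-butyldimethylsilyl)oxy]phenyl}-4-methoxy-2-oxobut-3-enoyl chloride | CO/C(=C/C(=O)C(Cl)=O)c1cc(O[Si](C)(C)C(C)(C)C)ccc1O[Si](C)(C)C(C)(C)C | intermediate (not isolated)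
16 | 2-(trimethylsilyl)ethyl (3E)-4-{2,5-bis[(tert-butyldimethylsilyl)oxy]phenyl}-4-methoxy-2-oxobut-3-enoate | CO/C(=C/C(=O)C(=O)OCC[Si](C)(C)C)c1cc(O[Si](C)(C)C(C)(C)C)ccc1O[Si](C)(C)C(C)(C)C | intermediate
17 | 2-(trimethylsilyl)ethyl (2R)-2-[(1E)-2-{2,5-bis[(tert-butyldimethylsilyl)oxy]phenyl}-2-methoxyethenyl]-6-[(3E)-5-{[(2E)-3-{4-[(tert-butyldimethylsilyl)oxy]phenyl}prop-2-enoyl]oxy}-4-methylpent-3-en-1-yl]-2,3,4,7-tetrahydrooxepine-2-carboxylate | C/C(=C\CCC1=CCC[C@@](/C=C(/OC)c2cc(O[Si](C)(C)C(C)(C)C)ccc2O[Si](C)(C)C(C)(C)C)(C(=O)OCC[Si](C)(C)C)OC1)COC(=O)/C=C/c1ccc(O[Si](C)(C)C(C)(C)C)cc1 | intermediate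
18 | (2R)-2-[(1E)-2-(2,5-dihydroxyphenyl)-2-methoxyethenyl]-6-[(3E)-5-{[(2E)-3-(4-hydroxyphenyl)prop-2-enoyl]oxy}-4-methylpent-3-en-1-yl]-2,3,4,7-tetrahydrooxepine-2-carboxylic acid (formed as its tetrabutylammonium salts) | C/C(=C\CCC1=CCC[C@@](/C=C(/OC)c2cc(O)ccc2O)(C(=O)O)OC1)COC(=O)/C=C/c1ccc(O)cc1 | intermediate (not isolated)
19 | (2R)-2-[2-(2,5-dihydroxyphenyl)-2-oxoethyl]-6-[(3E)-5-{[(2E)-3-(4-hydroxyphenyl)prop-2-enoyl]oxy}-4-methylpent-3-en-1-yl]-2,3,4,7-tetrahydrooxepine-2-carboxylic acid (CNP0602535.1) | C/C(=C\CCC1=CCC[C@@](CC(=O)c2cc(O)ccc2O)(C(=O)O)OC1)COC(=O)/C=C/c1ccc(O)cc1 | target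

**Totals**
Total step count: 10.
Longest linear sequence: 6 steps (steps 1, 2, 3, 5, 9, 10).

**Steps most likely to fail**

Step 9 (labelled step). The rhodacycle may collapse to dienes by β-hydride elimination before the ketone inserts, the ketone may insert with the reverse orientation, the C–O bond may close at the inner allyl carbon to a five-membered ring, or facial selectivity may be poor. The fallback uses known chemistry and closes the ring by alkene metathesis at C5=C6; it sets out from 16 and comes back to the route at 17. But-3-enylmagnesium bromide and ZnCl2 give di(but-3-en-1-yl)zinc F1. A catalytic enantioselective dialkylzinc 1,2-addition to the ketone of 16 (Ti(OiPr)4, chiral trans-cyclohexane-1,2-diamine bis(sulfonamide) diol ligand, toluene) should give the tertiary alcohol 2-(trimethylsilyl)ethyl (2R,3E)-4-{2,5-bis[(tert-butyldimethylsilyl)oxy]phenyl}-2-(but-3-en-1-yl)-2-hydroxy-4-methoxybut-3-enoate F2. O-Alkylation (NaH, 2,3-dibromopropene, DMF, 0 °C) should give the 2-bromoallyl ether 2-(trimethylsilyl)ethyl (2R,3E)-4-{2,5-bis[(tert-butyldimethylsilyl)oxy]phenyl}-2-[(2-bromoprop-2-en-1-yl)oxy]-2-(but-3-en-1-yl)-4-methoxybut-3-enoate F3. For the side chain, a Wittig reaction of acrolein with ethyl 2-(triphenylphosphoranylidene)propanoate should give ethyl (2E)-2-methylpenta-2,4-dienoate F4, DIBAL-H reduction should give (2E)-2-methylpenta-2,4-dien-1-ol F5, and carbodiimide esterification with 9 should give (2E)-2-methylpenta-2,4-dien-1-yl (2E)-3-{4-[(tert-butyldimethylsilyl)oxy]phenyl}prop-2-enoate F6. Hydroboration of the terminal vinyl group of F6 with 9-BBN should give the alkylborane 9-[(3E)-5-{[(2E)-3-{4-[(tert-butyldimethylsilyl)oxy]phenyl}prop-2-enoyl]oxy}-4-methylpent-3-en-1-yl]-9-borabicyclo[3.3.1]nonane F7. This is coupled in the same flask with F3 in a B-alkyl Suzuki–Miyaura reaction (Pd(dppf)Cl2, AsPh3, K3PO4, DMF/THF/H2O, rt) to give the triene 2-(trimethylsilyl)ethyl (2R,3E)-4-{2,5-bis[(tert-butyldimethylsilyl)oxy]phenyl}-2-(but-3-en-1-yl)-4-methoxy-2-{[(5E)-7-{[(2E)-3-{4-[(tert-butyldimethylsilyl)oxy]phenyl}prop-2-enoyl]oxy}-6-methyl-2-methylidenehept-5-en-1-yl]oxy}but-3-enoate F8. Ring-closing metathesis of F8 (second-generation Hoveyda–Grubbs catalyst, CH2Cl2, 40 °C) between the but-3-enyl group and the 1,1-disubstituted alkene should form C5=C6 and return 17.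

Step 10. The allylic coumarate ester may be partly cleaved or the silylethyl ester may leave sluggishly under fluoride, the hydroquinone anion may oxidise, and the ring oxygen may be lost by β-elimination once the ketone is free. The fallback replaces the fluoride-labile ester by an acid-labile one, so that the end game is acidic throughout; it sets out from 13 (with 14, through acid chloride 15) and comes back at 19. Quenching 15 with 4-methoxybenzyl alcohol and 2,6-lutidine should give 4-methoxybenzyl (3E)-4-{2,5-bis[(tert-butyldimethylsilyl)oxy]phenyl}-4-methoxy-2-oxobut-3-enoate F9. This is taken through step 9 with 10 to 4-methoxybenzyl (2R)-2-[(1E)-2-{2,5-bis[(tert-butyldimethylsilyl)oxy]phenyl}-2-methoxyethenyl]-6-[(3E)-5-{[(2E)-3-{4-[(tert-butyldimethylsilyl)oxy]phenyl}prop-2-enoyl]oxy}-4-methylpent-3-en-1-yl]-2,3,4,7-tetrahydrooxepine-2-carboxylate F10. Dilute TFA with anisole in CH2Cl2 at 0 °C and aqueous work-up should cleave the benzyl ester and hydrolyse the enol ether to (2R)-2-(2-{2,5-bis[(tert-butyldimethylsilyl)oxy]phenyl}-2-oxoethyl)-6-[(3E)-5-{[(2E)-3-{4-[(tert-butyldimethylsilyl)oxy]phenyl}prop-2-enoyl]oxy}-4-methylpent-3-en-1-yl]-2,3,4,7-tetrahydrooxepine-2-carboxylic acid F11. KHF2 in MeOH at rt then removes the three aryl silyl ethers under near-neutral conditions to give 19.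

Step 2. The allylic alcohol may be over-oxidised to the enal, conversion may stay incomplete, and the ketone may be oxidised at its α-position. The fallback brings the oxygen in with the alkylating agent instead of oxidising a C–H bond; it sets out from 1 (as its lithium enolate 3) and comes back at 5. Opening of 2-methyl-2-vinyloxirane with TiCl4 (CH2Cl2, −85 °C, SN2′) should give (2E)-4-chloro-2-methylbut-2-en-1-ol F12, and TBSCl/imidazole its silyl ether tert-butyl{[(2E)-4-chloro-2-methylbut-2-en-1-yl]oxy}dimethylsilane F13. Alkylation of enolate 3 with F13 (NaI cat., THF, −78 °C to 0 °C) should give (4E)-6-[(tert-butyldimethylsilyl)oxy]-1-cyclopropyl-5-methylhex-4-en-1-one F14, and TBAF in THF returns 5.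

**Further compounds**
F1 | step 9 | di(but-3-en-1-yl)zinc | C=CCC[Zn]CCC=C
F2 | step 9 | 2-(trimethylsilyl)ethyl (2R,3E)-4-{2,5-bis[(tert-butyldimethylsilyl)oxy]phenyl}-2-(but-3-en-1-yl)-2-hydroxy-4-methoxybut-3-enoate | C=CCC[C@@](O)(/C=C(/OC)c1cc(O[Si](C)(C)C(C)(C)C)ccc1O[Si](C)(C)C(C)(C)C)C(=O)OCC[Si](C)(C)C
F3 | step 9 | 2-(trimethylsilyl)ethyl (2R,3E)-4-{2,5-bis[(tert-butyldimethylsilyl)oxy]phenyl}-2-[(2-bromoprop-2-en-1-yl)oxy]-2-(but-3-en-1-yl)-4-methoxybut-3-enoate | C=CCC[C@@](OCC(Br)=C)(/C=C(/OC)c1cc(O[Si](C)(C)C(C)(C)C)ccc1O[Si](C)(C)C(C)(C)C)C(=O)OCC[Si](C)(C)C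
F4 | step 9 | ethyl (2E)-2-methylpenta-2,4-dienoate | C=C/C=C(\C)C(=O)OCC
F5 | step 9 | (2E)-2-methylpenta-2,4-dien-1-ol | C=C/C=C(\C)CO
F6 | step 9 | (2E)-2-methylpenta-2,4-dien-1-yl (2E)-3-{4-[(tert-butyldimethylsilyl)oxy]phenyl}prop-2-enoate | C=C/C=C(\C)COC(=O)/C=C/c1ccc(O[Si](C)(C)C(C)(C)C)cc1
F7 | step 9 | 9-[(3E)-5-{[(2E)-3-{4-[(tert-butyldimethylsilyl)oxy]phenyl}prop-2-enoyl]oxy}-4-methylpent-3-en-1-yl]-9-borabicyclo[3.3.1]nonane | C/C(=C\CCB1C2CCCC1CCC2)COC(=O)/C=C/c1ccc(O[Si](C)(C)C(C)(C)C)cc1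
F8 | step 9 | 2-(trimethylsilyl)ethyl (2R,3E)-4-{2,5-bis[(tert-butyldimethylsilyl)oxy]phenyl}-2-(but-3-en-1-yl)-4-methoxy-2-{[(5E)-7-{[(2E)-3-{4-[(tert-butyldimethylsilyl)oxy]phenyl}prop-2-enoyl]oxy}-6-methyl-2-methylidenehept-5-en-1-yl]oxy}but-3-enoate | C=CCC[C@@](OCC(=C)CC/C=C(\C)COC(=O)/C=C/c1ccc(O[Si](C)(C)C(C)(C)C)cc1)(/C=C(/OC)c1cc(O[Si](C)(C)C(C)(C)C)ccc1O[Si](C)(C)C(C)(C)C)C(=O)OCC[Si](C)(C)C
F9 | step 10 | 4-methoxybenzyl (3E)-4-{2,5-bis[(tert-butyldimethylsilyl)oxy]phenyl}-4-methoxy-2-oxobut-3-enoate | CO/C(=C/C(=O)C(=O)OCc1ccc(OC)cc1)c1cc(O[Si](C)(C)C(C)(C)C)ccc1O[Si](C)(C)C(C)(C)C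
F10 | step 10 | 4-methoxybenzyl (2R)-2-[(1E)-2-{2,5-bis[(tert-butyldimethylsilyl)oxy]phenyl}-2-methoxyethenyl]-6-[(3E)-5-{[(2E)-3-{4-[(tert-butyldimethylsilyl)oxy]phenyl}prop-2-enoyl]oxy}-4-methylpent-3-en-1-yl]-2,3,4,7-tetrahydrooxepine-2-carboxylate | C/C(=C\CCC1=CCC[C@@](/C=C(/OC)c2cc(O[Si](C)(C)C(C)(C)C)ccc2O[Si](C)(C)C(C)(C)C)(C(=O)OCc2ccc(OC)cc2)OC1)COC(=O)/C=C/c1ccc(O[Si](C)(C)C(C)(C)C)cc1
F11 | step 10 | (2R)-2-(2-{2,5-bis[(tert-butyldimethylsilyl)oxy]phenyl}-2-oxoethyl)-6-[(3E)-5-{[(2E)-3-{4-[(tert-butyldimethylsilyl)oxy]phenyl}prop-2-enoyl]oxy}-4-methylpent-3-en-1-yl]-2,3,4,7-tetrahydrooxepine-2-carboxylic acid | C/C(=C\CCC1=CCC[C@@](CC(=O)c2cc(O[Si](C)(C)C(C)(C)C)ccc2O[Si](C)(C)C(C)(C)C)(C(=O)O)OC1)COC(=O)/C=C/c1ccc(O[Si](C)(C)C(C)(C)C)cc1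
F12 | step 2 | (2E)-4-chloro-2-methylbut-2-en-1-ol | C/C(=C\CCl)CO
F13 | step 2 | tert-butyl{[(2E)-4-chloro-2-methylbut-2-en-1-yl]oxy}dimethylsilane | C/C(=C\CCl)CO[Si](C)(C)C(C)(C)C
F14 | step 2 | (4E)-6-[(tert-butyldimethylsilyl)oxy]-1-cyclopropyl-5-methylhex-4-en-1-one | C/C(=C\CCC(=O)C1CC1)CO[Si](C)(C)C(C)(C)C
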